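The carbocycle is detached from the γ-pyrone at C8a–C8 and C4a–C5, the two bonds that join the pyrone C4a=C8a double bond to the cis-disposed carbinol carbons C5 and C8. An enantiopure 6-(methylsulfinyl)-4-pyranone acts as a chiral "pyranyne" equivalent. Its sulfinyl-bearing double bond undergoes a Diels–Alder reaction with (1E,3E)-1,4-bis(silyloxy)butadiene; loss of methanesulfenic acid in the same flask then restores the pyrone. This closes the six-membered ring and sets C5 and C8 in one operation. anti-Epoxidation of the resulting C6=C7 alkene and acid hydrolysis, steered to C6 by the protonated pyrone, complete the tetraol.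

Key step: step 5

Assumption: the sulfinyl dienophile is taken to follow the usual model for enantiopure β-sulfinyl enones and sulfinylquinones (S=O s-cis to C=C, diene anti to the S-alkyl group, endo to the ring); step 3 can supply either sulfoxide, and whichever diethyl tartrate antipode leads on to (5R,8S)-12 is used.
Remark: compounds 1, 4 and 9 are taken as commercially available.

Step 1
Reactants: 1 3-(3-hydroxy-4-methoxyphenyl)propanoic acid
Product: 3 3-[4-methoxy-3-(methoxymethoxy)phenyl]propanoic acid, via bis-MOM derivative 2 (not isolated)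
Conditions: MOMCl (2.4 equiv), i-Pr2NEt, CH2Cl2, 0 °C → rt; then LiOH, THF–H2O, 0 °C → rt; 1 M HCl to pH 4, 0 °C
Reagents that add atoms: chloromethyl methyl ether, COCCl; lithium hydroxide, [Li+].[OH-]
Why: Williamson-type O-alkylation of both the phenol and the acid, followed by chemoselective saponification of the methoxymethyl ester (the hydroxide oxygen enters the carboxyl group), should leave the phenol as a base-stable MOM ether that is shed in the final acidic step; no stereocentre is involved.

Step 2
Reactants: 3 3-[4-methoxy-3-(methoxymethoxy)phenyl]propanoic acid; 4 4,4-bis(methylsulfanyl)but-3-en-2-one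
Product: 7 2-{2-[4-methoxy-3-(methoxymethoxy)phenyl]ethyl}-6-(methylsulfanyl)-4H-pyran-4-one, via acyl imidazolide 5 (not isolated), via diketone 6 (not isolated)
Conditions: i) 3, CDI, THF, rt; ii) 4, LiHMDS (2.2 equiv), THF, −78 °C, then the solution from i), −78 → 0 °C; iii) AcOH, 60 °C
Reagents that add atoms: none
Why: Claisen-type C-acylation of the lithium enolate of the α-oxoketene dithioacetal 4 by the acyl imidazolide gives β-diketone 6, whose enol oxygen then adds to the bis(methylsulfanyl)vinyl terminus and expels methanethiol (6-endo addition–elimination, the dithioacetal variant of the 4-pyranone synthesis from acylated 4-methoxybut-3-en-2-one), leaving one SMe group on the ring carbon that becomes C8a.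

Step 3
Reactants: 7 2-{2-[4-methoxy-3-(methoxymethoxy)phenyl]ethyl}-6-(methylsulfanyl)-4H-pyran-4-one
Product: 8 2-{2-[4-methoxy-3-(methoxymethoxy)phenyl]ethyl}-6-(methanesulfinyl)-4H-pyran-4-one
Conditions: Ti(OiPr)4 (0.2 equiv), diethyl tartrate (0.8 equiv, the antipode that gives the sulfoxide needed in step 5), i-PrOH, 4 Å MS, cumene hydroperoxide (1.1 equiv), CH2Cl2, −20 °C; recrystallisation
Reagents that add atoms: cumene hydroperoxide, CC(C)(OO)c1ccccc1
Why: Kagan oxidation (Ti/tartrate/hydroperoxide enantioselective sulfoxidation): the reagent should distinguish the large pyranonyl from the small methyl group on sulfur as it does aryl from methyl, so that enantiopure tartrate should give one sulfoxide enantiomer, the sulfur stereocentre being set by the reagent and its purity raised by crystallisation.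

Step 4
Reactants: 9 (1E,3E)-buta-1,3-diene-1,4-diyl diacetate
Product: 10 (1E,3E)-1,4-bis[(tert-butyldimethylsilyl)oxy]buta-1,3-diene
Conditions: MeLi (4.2 equiv), DME, −78 → 0 °C; TBSCl (2.4 equiv), DMPU, −78 °C → rt
Reagents that add atoms: tert-butyldimethylsilyl chloride, CC(C)(C)[Si](C)(C)Cl
Why: both enol acetates are cleaved by methyllithium (acyl transfer, the acetyl groups ending as tert-butoxide) to the dilithium dienediolate with retention of the (E,E) geometry, and O-silylation should trap it as the electron-rich diene.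

Step 5
Reactants: 8 2-{2-[4-methoxy-3-(methoxymethoxy)phenyl]ethyl}-6-(methanesulfinyl)-4H-pyran-4-one (the enantiomer that gives 12); 10 (1E,3E)-1,4-bis[(tert-butyldimethylsilyl)oxy]buta-1,3-diene
Product: 12 (5R,8S)-5,8-bis[(tert-butyldimethylsilyl)oxy]-2-{2-[4-methoxy-3-(methoxymethoxy)phenyl]ethyl}-5,8-dihydro-4H-chromen-4-one, via cis-fused cycloadduct 11 (not isolated)
Conditions: 10 (2.5 equiv), BHT (cat.), PhMe, 80 °C, sealed tube
Reagents that add atoms: none
Why: The sulfinyl- and carbonyl-activated C5=C6 bond of 8 (the future C4a=C8a bond) is the 2π partner in a concerted, suprafacial normal-demand [4+2] cycloaddition with the electron-rich s-cis diene 10, which forms C8a–C8 and C4a–C5 together; the β-sulfinyl ketone 11 should then lose methanesulfenic acid by thermal syn-elimination across C8a–C4a, where sulfur and the acidic α-keto hydrogen are cis, so that the pyranone is restored and the sulfoxide has served as a traceless chiral alkyne equivalent. The closest known reaction type is the tandem Diels–Alder/sulfoxide elimination of enantiopure 2-sulfinyl-1,4-benzoquinones and β-sulfinyl enones with 1-oxygenated dienes. The cyclohexene ring is closed in the intermolecular cycloaddition itself (six-membered, both new σ-bonds made on one face of each partner). The cis relation of the C5 and C8 silyloxy groups follows from the (E,E) geometry of 10; their absolute configuration is set by sulfur, because in the s-cis S=O/C=C conformer of the sulfoxide the S-methyl group shields one face, the diene should add to the lone-pair face with its inner carbons under the pyranone ring (endo), and after elimination this gives (5R,8S) from 8 of the appropriate handedness. The step needs π-facial and endo selectivity (an exo adduct on the same face would lead to the enantiomer), chemoselectivity for C5=C6 over C2=C3 (only the former carries the sulfinyl group) and elimination towards C4a and not C8, which the α-keto acidity of H-4a should secure; regiochemistry is not an issue because 10 is C2-symmetric.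

Step 6
Reactants: 12 (5R,8S)-5,8-bis[(tert-butyldimethylsilyl)oxy]-2-{2-[4-methoxy-3-(methoxymethoxy)phenyl]ethyl}-5,8-dihydro-4H-chromen-4-one
Product: 13 (5S,6S,7R,8S)-5,8-bis[(tert-butyldimethylsilyl)oxy]-6,7-epoxy-2-{2-[4-methoxy-3-(methoxymethoxy)phenyl]ethyl}-5,6,7,8-tetrahydro-4H-chromen-4-one (epoxide oxygen anti to both silyloxy groups)
Conditions: m-CPBA (1.5 equiv), NaHCO3, CH2Cl2, 0 °C → rt
Reagents that add atoms: m-chloroperbenzoic acid, OOC(=O)c1cccc(Cl)c1
Why: Prilezhaev epoxidation of the only electron-normal alkene (both pyranone C=C bonds are deactivated as a vinylogous ester); the two silyloxy groups stand on the same face of the boat-like dihydro ring and the peracid should add to the opposite face, which fixes the C7–O bond anti to O5 and O8.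

Step 7
Reactants: 13 (5S,6S,7R,8S)-5,8-bis[(tert-butyldimethylsilyl)oxy]-6,7-epoxy-2-{2-[4-methoxy-3-(methoxymethoxy)phenyl]ethyl}-5,6,7,8-tetrahydro-4H-chromen-4-one
Product: 14 (5S,6S,7R,8S)-5,6,7,8-tetrahydroxy-2-[2-(3-hydroxy-4-methoxyphenyl)ethyl]-5,6,7,8-tetrahydro-4H-chromen-4-one
Conditions: TFA–H2O (3:1), 0 °C → rt; evaporation
Reagents that add atoms: water, O
Why: acid-catalysed epoxide hydrolysis (A-2, anti opening) with concomitant cleavage of the two silyl ethers and the MOM ether; in TFA the pyranone is O-protonated to a 4-hydroxypyrylium ion whose positive charge sits on C8a (and C2, C4) but not on C4a, so that charge build-up at C7 (two bonds from C8a) is disfavoured and water should attack C6 with inversion from the face of O5/O8, giving the 5,6-cis, 6,7-trans, 7,8-trans tetraol with C7 keeping the epoxide oxygen.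

Compound list
1 | 3-(3-hydroxy-4-methoxyphenyl)propanoic acid | COc1ccc(CCC(=O)O)cc1O | starting material
2 | methoxymethyl 3-[4-methoxy-3-(methoxymethoxy)phenyl]propanoate | COc1ccc(CCC(=O)OCOC)cc1OCOC | intermediate
3 | 3-[4-methoxy-3-(methoxymethoxy)phenyl]propanoic acid | COc1ccc(CCC(=O)O)cc1OCOC | intermediate
4 | 4,4-bis(methylsulfanyl)but-3-en-2-one | CC(=O)C=C(SC)SC | starting material
5 | 1-{3-[4-methoxy-3-(methoxymethoxy)phenyl]propanoyl}-1H-imidazole | COc1ccc(CCC(=O)n2ccnc2)cc1OCOC | intermediate
6 | 7-[4-methoxy-3-(methoxymethoxy)phenyl]-1,1-bis(methylsulfanyl)hept-1-ene-3,5-dione | COc1ccc(CCC(=O)CC(=O)C=C(SC)SC)cc1OCOC | intermediate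
7 | 2-{2-[4-methoxy-3-(methoxymethoxy)phenyl]ethyl}-6-(methylsulfanyl)-4H-pyran-4-one | COc1ccc(CCc2cc(=O)cc(SC)o2)cc1OCOC | intermediate
8 | 2-{2-[4-methoxy-3-(methoxymethoxy)phenyl]ethyl}-6-(methanesulfinyl)-4H-pyran-4-one (one enantiomer; sulfur stereochemistry not shown here or in 11 and F4) | COc1ccc(CCc2cc(=O)cc(o2)S(C)=O)cc1OCOC | intermediate
9 | (1E,3E)-buta-1,3-diene-1,4-diyl diacetate | CC(=O)O/C=C/C=C/OC(C)=O | starting material
10 | (1E,3E)-1,4-bis[(tert-butyldimethylsilyl)oxy]buta-1,3-diene | CC(C)(C)[Si](C)(C)O/C=C/C=C/O[Si](C)(C)C(C)(C)C | intermediate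
11 | cis-fused cycloadduct: 5,8-bis[(tert-butyldimethylsilyl)oxy]-8a-(methanesulfinyl)-2-{2-[4-methoxy-3-(methoxymethoxy)phenyl]ethyl}-4a,5,8,8a-tetrahydro-4H-chromen-4-one, H-4a cis to the sulfinyl group, both silyloxy groups cis to each other and trans to the sulfinyl group | CC(C)(C)[Si](C)(C)O[C@H]1C=C[C@@H](O[Si](C)(C)C(C)(C)C)[C@H]2C(=O)C=C(CCc3ccc(OC)c(OCOC)c3)O[C@@]12S(C)=O | intermediate
12 | (5R,8S)-5,8-bis[(tert-butyldimethylsilyl)oxy]-2-{2-[4-methoxy-3-(methoxymethoxy)phenyl]ethyl}-5,8-dihydro-4H-chromen-4-one | COc1ccc(CCc2cc(=O)c3c(o2)[C@@H](O[Si](C)(C)C(C)(C)C)C=C[C@H]3O[Si](C)(C)C(C)(C)C)cc1OCOC | intermediate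
13 | (5S,6S,7R,8S)-5,8-bis[(tert-butyldimethylsilyl)oxy]-6,7-epoxy-2-{2-[4-methoxy-3-(methoxymethoxy)phenyl]ethyl}-5,6,7,8-tetrahydro-4H-chromen-4-one | COc1ccc(CCc2cc(=O)c3c(o2)[C@@H](O[Si](C)(C)C(C)(C)C)[C@@H]2O[C@@H]2[C@H]3O[Si](C)(C)C(C)(C)C)cc1OCOC | intermediate
14 | (5S,6S,7R,8S)-5,6,7,8-tetrahydroxy-2-[2-(3-hydroxy-4-methoxyphenyl)ethyl]-5,6,7,8-tetrahydro-4H-chromen-4-one | COc1ccc(CCc2cc(=O)c3c(o2)[C@@H](O)[C@H](O)[C@@H](O)[C@H]3O)cc1O | target

Total step count: 7. Longest linear sequence: 6 steps (steps 1, 2, 3, 5, 6, 7); step 4 is a one-step side branch.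

Steps most likely to fail

Step 5. The ring oxygen on the dienophile double bond raises its LUMO, so the cycloaddition may be too slow at temperatures the diene tolerates, and desilylation by the liberated sulfenic acid may compete. Incomplete endo or π-facial control would also erode the enantiomeric purity of 12, because the ring-fusion stereocentres are erased on elimination. The fallback sets out from 7 and 10 and comes back at 12. Sulfide 7 is oxidised with excess m-CPBA to the sulfone 2-{2-[4-methoxy-3-(methoxymethoxy)phenyl]ethyl}-6-(methanesulfonyl)-4H-pyran-4-one F1, a far more electron-poor β-sulfonyl enone. Its cycloaddition with 10, followed by E1cB loss of methanesulfinate (Et3N), should give 12 as the racemate, that is together with its (5S,8R)-enantiomer F2. The two are separated by preparative chromatography on a chiral stationary phase, and 12 continues with step 6.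

Step 3. Oxidation of the electron-poor (vinylogous thioester) sulfur may be slow and the reagent may differentiate its two substituents poorly, giving low enantioselectivity, while over-oxidation to the sulfone consumes material. The fallback sets out from 7 and comes back at 12; it replaces catalytic sulfoxidation by an Andersen synthesis. The sulfone F1 (from 7 as above) is converted by addition–elimination with NaI in acetone (Finkelstein-type) into 6-iodo-2-{2-[4-methoxy-3-(methoxymethoxy)phenyl]ethyl}-4H-pyran-4-one F3. Iodine–magnesium exchange (i-PrMgCl·LiCl, THF, −78 °C) and trapping with diastereopure menthyl p-toluenesulfinate (the antipode that leads to 12) should give, with inversion at sulfur, 2-{2-[4-methoxy-3-(methoxymethoxy)phenyl]ethyl}-6-(4-methylbenzenesulfinyl)-4H-pyran-4-one F4. F4 has the same spatial arrangement at sulfur as 8 and takes its place in step 5, where p-toluenesulfenic acid is lost and 12 is formed.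

Step 7. Water may attack C7 instead of C6, especially once the silyl ethers have been cleaved, which would give the 5,6-trans/7,8-cis diastereomer; acid-promoted ionisation at C5 or dehydration towards the aromatic chromone may also compete. The fallback sets out from 12 and comes back at 14; it replaces the charge-based regiocontrol by neighbouring-group control.
- TBAF/AcOH should give the (5R,8S)-5,8-diol F5.
- TBSCl (1.05 equiv) with imidazole should silylate only the C8 hydroxyl, since the C5 hydroxyl is hydrogen-bonded to and screened by the peri C4 carbonyl, giving the 8-O-silyl ether F6.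
- Ac2O/DMAP/pyridine gives the 5-O-acetate F7, and m-CPBA its anti-epoxide F8.
- In TFA the C5 acetate should open the epoxide at C6 from its own face (acetoxonium ion). Addition of water then hydrolyses this ion and cleaves the silyl and MOM ethers, giving the 5-O-acetyl derivative of 14, F9.
- K2CO3 (cat.) in MeOH at 0 °C removes the acetate to give 14.

Further compounds
F1 | step 5 | 2-{2-[4-methoxy-3-(methoxymethoxy)phenyl]ethyl}-6-(methanesulfonyl)-4H-pyran-4-one | COc1ccc(CCc2cc(=O)cc(o2)S(C)(=O)=O)cc1OCOC
F2 | step 5 | (5S,8R)-5,8-bis[(tert-butyldimethylsilyl)oxy]-2-{2-[4-methoxy-3-(methoxymethoxy)phenyl]ethyl}-5,8-dihydro-4H-chromen-4-one | COc1ccc(CCc2cc(=O)c3c(o2)[C@H](O[Si](C)(C)C(C)(C)C)C=C[C@@H]3O[Si](C)(C)C(C)(C)C)cc1OCOC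
F3 | step 3 | 6-iodo-2-{2-[4-methoxy-3-(methoxymethoxy)phenyl]ethyl}-4H-pyran-4-one | COc1ccc(CCc2cc(=O)cc(I)o2)cc1OCOC
F4 | step 3 | 2-{2-[4-methoxy-3-(methoxymethoxy)phenyl]ethyl}-6-(4-methylbenzenesulfinyl)-4H-pyran-4-one | COc1ccc(CCc2cc(=O)cc(o2)S(=O)c2ccc(C)cc2)cc1OCOC
F5 | step 7 | (5R,8S)-5,8-dihydroxy-2-{2-[4-methoxy-3-(methoxymethoxy)phenyl]ethyl}-5,8-dihydro-4H-chromen-4-one | COc1ccc(CCc2cc(=O)c3c(o2)[C@@H](O)C=C[C@H]3O)cc1OCOC
F6 | step 7 | (5R,8S)-8-[(tert-butyldimethylsilyl)oxy]-5-hydroxy-2-{2-[4-methoxy-3-(methoxymethoxy)phenyl]ethyl}-5,8-dihydro-4H-chromen-4-one | COc1ccc(CCc2cc(=O)c3c(o2)[C@@H](O[Si](C)(C)C(C)(C)C)C=C[C@H]3O)cc1OCOC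
F7 | step 7 | (5R,8S)-5-acetoxy-8-[(tert-butyldimethylsilyl)oxy]-2-{2-[4-methoxy-3-(methoxymethoxy)phenyl]ethyl}-5,8-dihydro-4H-chromen-4-one | COc1ccc(CCc2cc(=O)c3c(o2)[C@@H](O[Si](C)(C)C(C)(C)C)C=C[C@H]3OC(C)=O)cc1OCOC
F8 | step 7 | anti-6,7-epoxide of F7 (epoxide oxygen opposite to the acetoxy and silyloxy groups) | COc1ccc(CCc2cc(=O)c3c(o2)[C@@H](O[Si](C)(C)C(C)(C)C)[C@@H]2O[C@@H]2[C@H]3OC(C)=O)cc1OCOC
F9 | step 7 | 5-O-acetyl derivative of 14 | COc1ccc(CCc2cc(=O)c3c(o2)[C@@H](O)[C@H](O)[C@@H](O)[C@H]3OC(C)=O)cc1O
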